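**Assumption:** the SMILES is taken literally, i.e. (1R,3S,4Z,6S,7R,8R,10S) in germacrane numbering, with a cis-fused 6,12-lactone and a cis 1,10-epoxide (C2 and C9 cis). Germacrane numbering (C1–C15) is used for atoms of all intermediates.

**Retrosynthetic overview**
1. Target 22 ⇐ acetylation of the C3 alcohol 21.
2. 21 ⇐ key step: intramolecular 2-(alkoxycarbonyl)allylboration of lactol 19 (C6–C7 bond) with in-situ lactonisation; the 10-membered carbocycle and the α-methylene lactone form together while the temporary lactol ring opens.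
3. 19 ⇐ epoxide from C8–OH-directed vanadium epoxidation of the Z alkene; allylboronate from the allylic bromide; bromide from cross-metathesis of vinyl carbinol 13 with methyl 2-(bromomethyl)acrylate.
4. 13 ⇐ ester-aldehyde 9: C3 end by Ni/Cr coupling with Z-iodo acetal 5 (then cyclic acetal), C8 end by DIBAL reduction and asymmetric vinylation.
5. 9 ⇐ Birch reduction/ozonolysis of 3-methylanisole; 5 ⇐ but-2-yn-1-ol. Ring order: epoxide (step 9), then carbocycle + lactone together (step 13).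

**Route**

Step 1
Reactants: 1 but-2-yn-1-ol
Product: 3 (2Z)-3-iodobut-2-en-1-ol, via cyclic sodium alkenylalanate 2 (not isolated)
Conditions: Red-Al, THF, 0 °C → rt; then I2, −78 → 0 °C
Reagents that add atoms: iodine, II
Why: Alkoxide-directed trans-hydroalumination of the propargylic alcohol puts aluminium on C3 cis to CH2O in alanate 2, and iodinolysis with retention gives only the (Z)-vinyl iodide.

Step 2
Reactants: 3 (2Z)-3-iodobut-2-en-1-ol
Product: 5 (2Z)-3-iodo-1,1-dimethoxybut-2-ene, via (2Z)-3-iodobut-2-enal 4 (not isolated)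
Conditions: MnO2, CH2Cl2, rt; filter; then HC(OMe)3, MeOH, PPTS (cat.), rt
Reagents that add atoms: trimethyl orthoformate, COC(OC)OC; methanol, CO
Why: Allylic MnO2 oxidation leaves the vinyl iodide intact, and the labile Z-enal is acetalised at once (acid-catalysed acetalisation) so that it cannot isomerise or self-couple in the later Ni/Cr step.

Step 3
Reactants: 6 3-methylanisole
Product: 7 1-methoxy-5-methylcyclohexa-1,4-diene
Conditions: Li, NH3(l), THF, t-BuOH, −78 → −33 °C
Reagents that add atoms: none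
Why: Birch reduction of the anisole gives the 2,5-dihydro product with methoxy and methyl on the two remaining double bonds.

Step 4
Reactants: 7 1-methoxy-5-methylcyclohexa-1,4-diene
Product: 9 methyl (3Z)-3-methyl-6-oxohex-3-enoate, via α-methoxy hydroperoxide 8 (not isolated)
Conditions: O3 (1 equiv), CH2Cl2/MeOH, −78 °C; then Me2S, −78 °C → rt
Reagents that add atoms: ozone, O=[O+][O-]
Why: Ozonolysis is selective for the electron-rich enol-ether double bond and gives the ester (C8) and aldehyde (C3) termini, while the trisubstituted alkene keeps the ring-derived Z geometry (C9 and C2 cis).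

Step 5
Reactants: 9 methyl (3Z)-3-methyl-6-oxohex-3-enoate; 5 (2Z)-3-iodo-1,1-dimethoxybut-2-ene
Product: 11 methyl (3Z)-5-[(2S)-5-methoxy-3-methyl-2,5-dihydrofuran-2-yl]-3-methylpent-3-enoate, via open-chain hydroxy acetal 10 (not isolated)
Conditions: CrCl2 (4 equiv), NiCl2 (2 mol%), chiral sulfonamide–oxazoline ligand (enantiomer giving Re-face addition), Et3N, THF, rt; then PPTS (cat.), CH2Cl2, rt
Reagents that add atoms: none
Why: Nozaki–Hiyama–Kishi Ni/Cr coupling adds the vinyl iodide to the aldehyde with retention of Z geometry, the chiral ligand sets C3 (S), and acid then closes the Z-γ-hydroxy acetal 10 to the 2-methoxy-2,5-dihydrofuran (transacetalisation), which masks both the C3 hydroxyl and the C6 aldehyde (formed as both C6 acetal epimers, of no consequence).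

Step 6
Reactants: 11 methyl (3Z)-5-[(2S)-5-methoxy-3-methyl-2,5-dihydrofuran-2-yl]-3-methylpent-3-enoate
Product: 12 (3Z)-5-[(2S)-5-methoxy-3-methyl-2,5-dihydrofuran-2-yl]-3-methylpent-3-enal
Conditions: DIBAL-H (1.1 equiv), CH2Cl2, −78 °C; Rochelle salt
Reagents that add atoms: none
Why: Partial ester reduction with DIBAL-H stops at the aldehyde through the stable aluminium hemiacetal and leaves the cyclic acetal untouched.

Step 7
Reactants: 12 (3Z)-5-[(2S)-5-methoxy-3-methyl-2,5-dihydrofuran-2-yl]-3-methylpent-3-enal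
Product: 13 (3R,5Z)-7-[(2S)-5-methoxy-3-methyl-2,5-dihydrofuran-2-yl]-5-methylhepta-1,5-dien-3-ol
Conditions: (CH2=CH)2Zn [from CH2=CHMgBr, ZnCl2], (−)-MIB (10 mol%), toluene/hexane, −20 → 0 °C
Reagents that add atoms: divinylzinc, C=C[Zn]C=C (made from vinylmagnesium bromide, C=C[Mg]Br)
Why: Amino-alcohol-catalysed organozinc addition delivers vinyl to the Si face of the aldehyde with (−)-MIB and sets C8 (R) under reagent control.

Step 8
Reactants: 13 (3R,5Z)-7-[(2S)-5-methoxy-3-methyl-2,5-dihydrofuran-2-yl]-5-methylhepta-1,5-dien-3-ol; 14 methyl 2-(bromomethyl)acrylate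
Product: 15 methyl (2Z,4R,6Z)-2-(bromomethyl)-4-hydroxy-8-[(2S)-5-methoxy-3-methyl-2,5-dihydrofuran-2-yl]-6-methylocta-2,6-dienoate
Conditions: Hoveyda–Grubbs II (10 mol%), 14 (5 equiv), 1,4-benzoquinone (10 mol%), CH2Cl2, 40 °C
Reagents that add atoms: none
Why: Olefin cross-metathesis of the terminal vinyl group with the 1,1-disubstituted acrylate gives the trisubstituted enoate with the ester trans to C8, the trisubstituted chain and ring alkenes being inert to the catalyst.

Step 9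
Reactants: 15 methyl (2Z,4R,6Z)-2-(bromomethyl)-4-hydroxy-8-[(2S)-5-methoxy-3-methyl-2,5-dihydrofuran-2-yl]-6-methylocta-2,6-dienoate
Product: 16 methyl (2Z,4R)-2-(bromomethyl)-4-hydroxy-5-[(2S,3R)-3-{[(2S)-5-methoxy-3-methyl-2,5-dihydrofuran-2-yl]methyl}-2-methyloxiran-2-yl]pent-2-enoate
Conditions: VO(acac)2 (5 mol%), t-BuOOH, CH2Cl2, 0 °C → rt
Reagents that add atoms: tert-butyl hydroperoxide, CC(C)(C)OO
Why: Vanadium-catalysed hydroxyl-directed epoxidation of the homoallylic alcohol goes through a chair-like vanadate transition state with the C7 side chain equatorial, so oxygen is delivered syn to the C8 hydroxyl (C10 S, C1 R; cis epoxide from the Z alkene), while the electron-poor enoate and the undirected dihydrofuran alkene are left alone.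

Step 10
Reactants: 16 methyl (2Z,4R)-2-(bromomethyl)-4-hydroxy-5-[(2S,3R)-3-{[(2S)-5-methoxy-3-methyl-2,5-dihydrofuran-2-yl]methyl}-2-methyloxiran-2-yl]pent-2-enoate
Product: 17 methyl (2E,4R)-4-hydroxy-5-[(2S,3R)-3-{[(2S)-5-methoxy-3-methyl-2,5-dihydrofuran-2-yl]methyl}-2-methyloxiran-2-yl]-2-[(4,4,5,5-tetramethyl-1,3,2-dioxaborolan-2-yl)methyl]pent-2-enoate
Conditions: B2pin2 (1.2 equiv), Pd2(dba)3 (2.5 mol%), THF, 50 °C
Reagents that add atoms: bis(pinacolato)diboron, CC1(C)OB(OC1(C)C)B1OC(C)(C)C(C)(C)O1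
Why: Palladium(0)-catalysed borylation of the allylic bromide (π-allyl palladium, transmetalation with B2pin2) gives the linear 2-(methoxycarbonyl)allylboronate with C8 cis to CH2B, an allyl donor that cannot undergo reductive 1,4-elimination once C8 is acylated.

Step 11
Reactants: 17 methyl (2E,4R)-4-hydroxy-5-[(2S,3R)-3-{[(2S)-5-methoxy-3-methyl-2,5-dihydrofuran-2-yl]methyl}-2-methyloxiran-2-yl]-2-[(4,4,5,5-tetramethyl-1,3,2-dioxaborolan-2-yl)methyl]pent-2-enoate
Product: 18 methyl (2E,4R)-5-[(2S,3R)-3-{[(2S)-5-methoxy-3-methyl-2,5-dihydrofuran-2-yl]methyl}-2-methyloxiran-2-yl]-4-[(2-methylprop-2-enoyl)oxy]-2-[(4,4,5,5-tetramethyl-1,3,2-dioxaborolan-2-yl)methyl]pent-2-enoate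
Conditions: methacryloyl chloride, Et3N, DMAP (cat.), CH2Cl2, 0 °C
Reagents that add atoms: methacryloyl chloride, CC(=C)C(=O)Cl
Why: DMAP-catalysed acylation of the only free hydroxyl installs the C8 methacrylate; the allylboronate has no aldehyde partner yet and the epoxide is inert.

Step 12
Reactants: 18 methyl (2E,4R)-5-[(2S,3R)-3-{[(2S)-5-methoxy-3-methyl-2,5-dihydrofuran-2-yl]methyl}-2-methyloxiran-2-yl]-4-[(2-methylprop-2-enoyl)oxy]-2-[(4,4,5,5-tetramethyl-1,3,2-dioxaborolan-2-yl)methyl]pent-2-enoate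
Product: 19 methyl (2E,4R)-5-[(2S,3R)-3-{[(2S)-5-hydroxy-3-methyl-2,5-dihydrofuran-2-yl]methyl}-2-methyloxiran-2-yl]-4-[(2-methylprop-2-enoyl)oxy]-2-[(4,4,5,5-tetramethyl-1,3,2-dioxaborolan-2-yl)methyl]pent-2-enoate
Conditions: PPTS (cat.), acetone/H2O (10:1), 0 °C → rt
Reagents that add atoms: water, O
Why: The 2-methoxy-2,5-dihydrofuran is an allylic cyclic acetal that hydrolyses under very mild acid (acetal hydrolysis) to the lactol, the ring form of the Z-γ-hydroxy enal, at a pH the trisubstituted epoxide tolerates.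

Step 13
Reactants: 19 methyl (2E,4R)-5-[(2S,3R)-3-{[(2S)-5-hydroxy-3-methyl-2,5-dihydrofuran-2-yl]methyl}-2-methyloxiran-2-yl]-4-[(2-methylprop-2-enoyl)oxy]-2-[(4,4,5,5-tetramethyl-1,3,2-dioxaborolan-2-yl)methyl]pent-2-enoate
Product: 21 (1R,3S,4Z,6S,7R,8R,10S)-1,10-epoxy-3-hydroxy-8-(methacryloyloxy)germacra-4,11(13)-dien-12,6-olide, via macrocyclic pinacol borate 20 (not isolated)
Conditions: PhMe (2 mM), BHT (cat.), 80 °C; then PPTS (cat.), rt
Reagents that add atoms: none
Why: Proposed new method: at high dilution the lactol opens to the (Z)-γ-hydroxy enal, whose C6 aldehyde is allylborated intramolecularly by the 2-(alkoxycarbonyl)allylboronate through a closed six-membered chair transition state (B on C13, C7 as γ-carbon with C8 cis to CH2B, i.e. Z-crotyl type, giving the syn adduct and hence the cis lactone; A(1,3)-controlled attack anti to the C9 chain with H8 eclipsing the alkene fixes C6 S and C7 R relative to C8), after which the C6 borate 20 lactonises onto the methyl ester, the closest known reactions being the intermolecular 2-alkoxycarbonyl-allylboration/lactonisation of aldehydes and intramolecular allylborations that close medium rings.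

Step 14
Reactants: 21 (1R,3S,4Z,6S,7R,8R,10S)-1,10-epoxy-3-hydroxy-8-(methacryloyloxy)germacra-4,11(13)-dien-12,6-olide
Product: 22 (1R,3S,4Z,6S,7R,8R,10S)-3-acetoxy-1,10-epoxy-8-(methacryloyloxy)germacra-4,11(13)-dien-12,6-olide (CNP0267696.1)
Conditions: Ac2O, pyridine, DMAP (cat.), CH2Cl2, 0 °C → rt
Reagents that add atoms: acetic anhydride, CC(=O)OC(C)=O
Why: Acetylation of the single remaining hydroxyl (C3) completes the target without touching the α-methylene lactone, methacrylate or epoxide.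

**Compound list**
1 | but-2-yn-1-ol | CC#CCO | starting material
2 | cyclic sodium alkenylalanate (2,2-bis(2-methoxyethoxy)-3-methyl-2,5-dihydro-1,2-oxaaluminol-2-uide, Na salt) | [Na+].CC1=CCO[Al-]1(OCCOC)OCCOC | intermediate (not isolated)
3 | (2Z)-3-iodobut-2-en-1-ol | OC/C=C(/C)I | intermediate
4 | (2Z)-3-iodobut-2-enal | O=C/C=C(/C)I | intermediate (not isolated)
5 | (2Z)-3-iodo-1,1-dimethoxybut-2-ene | COC(OC)/C=C(/C)I | intermediate
6 | 3-methylanisole | COc1cccc(C)c1 | starting material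
7 | 1-methoxy-5-methylcyclohexa-1,4-diene | COC1=CCC=C(C)C1 | intermediate
8 | methyl (3Z)-6-hydroperoxy-6-methoxy-3-methylhex-3-enoate | COC(=O)C/C(C)=C\CC(OC)OO | intermediate (not isolated)
9 | methyl (3Z)-3-methyl-6-oxohex-3-enoate | COC(=O)C/C(C)=C\CC=O | intermediate
10 | methyl (3Z,6S,7Z)-6-hydroxy-9,9-dimethoxy-3,7-dimethylnona-3,7-dienoate | COC(=O)C/C(C)=C\C[C@H](O)/C(C)=C\C(OC)OC | intermediate (not isolated)
11 | methyl (3Z)-5-[(2S)-5-methoxy-3-methyl-2,5-dihydrofuran-2-yl]-3-methylpent-3-enoate (both acetal epimers) | COC(=O)C/C(C)=C\C[C@@H]1OC(OC)C=C1C | intermediate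
12 | (3Z)-5-[(2S)-5-methoxy-3-methyl-2,5-dihydrofuran-2-yl]-3-methylpent-3-enal | O=CC/C(C)=C\C[C@@H]1OC(OC)C=C1C | intermediate
13 | (3R,5Z)-7-[(2S)-5-methoxy-3-methyl-2,5-dihydrofuran-2-yl]-5-methylhepta-1,5-dien-3-ol | C=C[C@H](O)C/C(C)=C\C[C@@H]1OC(OC)C=C1C | intermediate
14 | methyl 2-(bromomethyl)acrylate | COC(=O)C(=C)CBr | starting material
15 | methyl (2Z,4R,6Z)-2-(bromomethyl)-4-hydroxy-8-[(2S)-5-methoxy-3-methyl-2,5-dihydrofuran-2-yl]-6-methylocta-2,6-dienoate | COC(=O)/C(CBr)=C/[C@H](O)C/C(C)=C\C[C@@H]1OC(OC)C=C1C | intermediate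
16 | methyl (2Z,4R)-2-(bromomethyl)-4-hydroxy-5-[(2S,3R)-3-{[(2S)-5-methoxy-3-methyl-2,5-dihydrofuran-2-yl]methyl}-2-methyloxiran-2-yl]pent-2-enoate | COC(=O)/C(CBr)=C/[C@H](O)C[C@]2(C)O[C@@H]2C[C@@H]1OC(OC)C=C1C | intermediate
17 | methyl (2E,4R)-4-hydroxy-5-[(2S,3R)-3-{[(2S)-5-methoxy-3-methyl-2,5-dihydrofuran-2-yl]methyl}-2-methyloxiran-2-yl]-2-[(4,4,5,5-tetramethyl-1,3,2-dioxaborolan-2-yl)methyl]pent-2-enoate | COC(=O)/C(CB3OC(C)(C)C(C)(C)O3)=C/[C@H](O)C[C@]2(C)O[C@@H]2C[C@@H]1OC(OC)C=C1C | intermediate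
18 | C8 methacrylate of 17 (methyl (2E,4R)-…-4-[(2-methylprop-2-enoyl)oxy]-…pent-2-enoate) | COC(=O)/C(CB3OC(C)(C)C(C)(C)O3)=C/[C@H](OC(=O)C(C)=C)C[C@]2(C)O[C@@H]2C[C@@H]1OC(OC)C=C1C | intermediate
19 | lactol of 18 (5-hydroxy-2,5-dihydrofuran in place of the methyl acetal) | COC(=O)/C(CB3OC(C)(C)C(C)(C)O3)=C/[C@H](OC(=O)C(C)=C)C[C@]2(C)O[C@@H]2C[C@@H]1OC(O)C=C1C | intermediate
20 | methyl (1R,3S,4Z,6S,7S,8R,10S)-1,10-epoxy-3-hydroxy-8-(methacryloyloxy)-6-[(4,4,5,5-tetramethyl-1,3,2-dioxaborolan-2-yl)oxy]germacra-4,11(13)-dien-12-oate | C=C(C)C(=O)O[C@@H]1C[C@]2(C)O[C@@H]2C[C@H](O)/C(C)=C\[C@H](OB3OC(C)(C)C(C)(C)O3)[C@@H]1C(=C)C(=O)OC | intermediate (not isolated)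
21 | (1R,3S,4Z,6S,7R,8R,10S)-1,10-epoxy-3-hydroxy-8-(methacryloyloxy)germacra-4,11(13)-dien-12,6-olide | C=C(C)C(=O)O[C@@H]1C[C@]2(C)O[C@@H]2C[C@H](O)/C(C)=C\[C@@H]2OC(=O)C(=C)[C@@H]21 | intermediate
22 | (1R,3S,4Z,6S,7R,8R,10S)-3-acetoxy-1,10-epoxy-8-(methacryloyloxy)germacra-4,11(13)-dien-12,6-olide | C=C(C)C(=O)O[C@@H]1C[C@]2(C)O[C@@H]2C[C@H](OC(C)=O)/C(C)=C\[C@@H]2OC(=O)C(=C)[C@@H]21 | target

**Totals**
Total steps: 14. Longest linear sequence: 12 (steps 3–14 from 3-methylanisole; equally steps 1, 2, 5–14 from but-2-yn-1-ol).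

**Three steps most likely to fail**

Step 13 (key ring closure). The ester-substituted allylboronate is a weak nucleophile, the closure is a dilute 10-membered ring formation, thermal 1,4-loss of the C8 methacrylate is conceivable, and ring strain may override the acyclic facial preference. The fallback sets out from 16 and comes back at 22. TESOTf/2,6-lutidine at −78 °C gives the C8 triethylsilyl ether of 16 F1, and PPTS in wet acetone gives its lactol F2. CrCl2 in DMF at high dilution then closes the ring by a Nozaki–Hiyama allylation with lactonisation; the silyl ether is not a leaving group for reductive 1,4-elimination of the allylchromium, which is why the methacrylate is postponed. This gives the 8-O-triethylsilyl analogue of 21 F3. Ac2O/pyridine gives the C3 acetate F4, HF·pyridine frees the C8 alcohol F5, and methacrylic anhydride/DMAP gives 22.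

Step 8 (cross-metathesis). A hindered allylic alcohol with a 1,1-disubstituted bromomethyl acrylate may react slowly or isomerise. The fallback sets out from 12 and comes back at 15. Zinc–ProPhenol-catalysed addition of methyl propiolate (ligand enantiomer for the 4R alcohol) gives the γ-hydroxy ynoate F6. Red-Al at −72 °C followed by NIS (hydroxyl-directed trans-hydroalumination, iodine at the α-carbon cis to C8) gives the α-iodo enoate F7. Stille coupling with (tributylstannyl)methanol gives the 2-(hydroxymethyl) enoate F8, and CBr4/PPh3 at 0 °C brominates the primary allylic alcohol selectively to give 15.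

Step 5 (enantiocontrol at C3). With no neighbouring stereocentre, the ligand-controlled Ni/Cr addition of a hindered trisubstituted vinyl iodide may give only moderate ee. The fallback sets out from 9 and 5 and comes back at 10. The ligand-free Ni/Cr coupling gives the racemic C6 alcohol corresponding to 10 F9, and Dess–Martin oxidation gives the Z-enone F10. Reduction with (R)-Me-CBS/catecholborane at −78 °C (alkenyl as the large group) gives (6S)-10, which is cyclised with PPTS to 11 as in step 5.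

**Further compounds**
F1 | step 13 | C8 triethylsilyl ether of 16, methyl (2Z,4R)-2-(bromomethyl)-5-[(2S,3R)-3-{[(2S)-5-methoxy-3-methyl-2,5-dihydrofuran-2-yl]methyl}-2-methyloxiran-2-yl]-4-(triethylsilyloxy)pent-2-enoate | COC(=O)/C(CBr)=C/[C@H](O[Si](CC)(CC)CC)C[C@]2(C)O[C@@H]2C[C@@H]1OC(OC)C=C1C
F2 | step 13 | lactol of F1 (5-hydroxy-2,5-dihydrofuran) | COC(=O)/C(CBr)=C/[C@H](O[Si](CC)(CC)CC)C[C@]2(C)O[C@@H]2C[C@@H]1OC(O)C=C1C
F3 | step 13 | (1R,3S,4Z,6S,7S,8R,10S)-1,10-epoxy-3-hydroxy-8-(triethylsilyloxy)germacra-4,11(13)-dien-12,6-olide | CC[Si](CC)(CC)O[C@@H]1C[C@]2(C)O[C@@H]2C[C@H](O)/C(C)=C\[C@@H]2OC(=O)C(=C)[C@@H]21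
F4 | step 13 | (1R,3S,4Z,6S,7S,8R,10S)-3-acetoxy-1,10-epoxy-8-(triethylsilyloxy)germacra-4,11(13)-dien-12,6-olide | CC[Si](CC)(CC)O[C@@H]1C[C@]2(C)O[C@@H]2C[C@H](OC(C)=O)/C(C)=C\[C@@H]2OC(=O)C(=C)[C@@H]21
F5 | step 13 | (1R,3S,4Z,6S,7R,8R,10S)-3-acetoxy-1,10-epoxy-8-hydroxygermacra-4,11(13)-dien-12,6-olide | O[C@@H]1C[C@]2(C)O[C@@H]2C[C@H](OC(C)=O)/C(C)=C\[C@@H]2OC(=O)C(=C)[C@@H]21
F6 | step 8 | methyl (4R,6Z)-4-hydroxy-8-[(2S)-5-methoxy-3-methyl-2,5-dihydrofuran-2-yl]-6-methyloct-6-en-2-ynoate | COC(=O)C#C[C@H](O)C/C(C)=C\C[C@@H]1OC(OC)C=C1C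
F7 | step 8 | methyl (2Z,4R,6Z)-4-hydroxy-2-iodo-8-[(2S)-5-methoxy-3-methyl-2,5-dihydrofuran-2-yl]-6-methylocta-2,6-dienoate | COC(=O)/C(I)=C/[C@H](O)C/C(C)=C\C[C@@H]1OC(OC)C=C1C
F8 | step 8 | methyl (2E,4R,6Z)-4-hydroxy-2-(hydroxymethyl)-8-[(2S)-5-methoxy-3-methyl-2,5-dihydrofuran-2-yl]-6-methylocta-2,6-dienoate | COC(=O)/C(CO)=C/[C@H](O)C/C(C)=C\C[C@@H]1OC(OC)C=C1C
F9 | step 5 | methyl (3Z,7Z)-6-hydroxy-9,9-dimethoxy-3,7-dimethylnona-3,7-dienoate, racemic at C6 | COC(=O)C/C(C)=C\CC(O)/C(C)=C\C(OC)OC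
F10 | step 5 | methyl (3Z,7Z)-9,9-dimethoxy-3,7-dimethyl-6-oxonona-3,7-dienoate | COC(=O)C/C(C)=C\CC(=O)/C(C)=C\C(OC)OC
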